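**Plan**
- Retrosynthesis: first remove the masks (two neopentyl C–O bonds, one benzyl C–O bond). Then cut ring C at three bonds at once, C4a–C4, C4–C3 and O1–C2. This leaves an A-ring aryl iodide, carbon monoxide and a B-ring arylacetylene.
- Enabling feature: C4 is a single carbonyl carbon between C4a of ring A and C3. The A-ring fragment (iodine on C4a, a hydroxyl on each neighbouring carbon, the sulfate on C7 opposite) has a mirror plane through C4a and C7, so O1 and O5 are the same oxygen until ring C closes.
- Forward: rings A and B are bought as benzenoids, and each receives its sulfate as a neutral neopentyl diester while it is still a simple phenol. Ring C is the only ring built, in the three-component step. Unmasking follows.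
- Stereochemistry: there is none to set, because the target is a flat flavone with no stereocentre, axis or configured double bond.

Key step: step 6

Remark: the target is achiral, so the question of a single enantiomer does not arise. The bis(hydrogen sulfate) as drawn is taken as the final form and is reached from its disodium salt.

**Step 1**
Reactants: 1 neopentyl alcohol (2,2-dimethylpropan-1-ol)
Product: 2 neopentyl chlorosulfate
Conditions: SO2Cl2, pyridine, Et2O, −78 °C → rt
Reagents that add atoms: sulfuryl chloride, O=S(=O)(Cl)Cl
Why: Chlorosulfonylation of a primary alcohol with sulfuryl chloride and pyridine is the standard route to alkyl chlorosulfates, and the neopentyl carbon resists the SN2 collapse to the alkyl chloride.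

**Step 2**
Reactants: 3 phloroglucinol (anhydrous, 3 equiv); 2 neopentyl chlorosulfate (1 equiv)
Product: 5 3,5-dihydroxyphenyl neopentyl sulfate, via sodium 3,5-dihydroxyphenolate 4 (not isolated)
Conditions: NaH (1 equiv), THF–DMPU, 0 °C; then 2, 0 °C → rt; water wash removes surplus 3
Reagents that add atoms: sodium hydride, [Na+].[H-] (its sodium sits in 4 only)
Why: This is O-sulfonylation of a phenoxide by an alkyl chlorosulfate (protected-sulfate method); the three hydroxyls of 3 are equivalent, so a threefold excess of the cheap, water-soluble triol against one equivalent of base and 2 should hold the reaction at the monoester.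

**Step 3**
Reactants: 5 3,5-dihydroxyphenyl neopentyl sulfate
Product: 6 3,5-dihydroxy-4-iodophenyl neopentyl sulfate
Conditions: I2 (1.0 equiv), NaHCO3, THF–H2O, 0 °C
Reagents that add atoms: iodine, II
Why: Electrophilic aromatic iodination under aqueous bicarbonate sends iodine to C2 of resorcinol and of 5-substituted resorcinols, and here the two alternative positions are also crowded by the neopentyl sulfate.

**Step 4**
Reactants: 7 4-(benzyloxy)-3-hydroxybenzaldehyde (catalogue compound)
Product: 8 2-(benzyloxy)-5-ethynylphenol
Conditions: dimethyl (1-diazo-2-oxopropyl)phosphonate, K2CO3 (3 equiv), MeOH, rt; NH4Cl work-up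
Reagents that add atoms: Ohira–Bestmann reagent, COP(=O)(OC)C(=[N+]=[N-])C(C)=O
Why: The Ohira–Bestmann variant of the Seyferth–Gilbert homologation turns aryl aldehydes into terminal alkynes, and the phenoxide present in the medium is meta to the formyl group and so does not deactivate it.

**Step 5**
Reactants: 8 2-(benzyloxy)-5-ethynylphenol; 2 neopentyl chlorosulfate
Product: 10 2-(benzyloxy)-5-ethynylphenyl neopentyl sulfate, via sodium 2-(benzyloxy)-5-ethynylphenolate 9 (not isolated)
Conditions: NaH (1.05 equiv), THF, 0 °C; then 2, 0 °C → rt
Reagents that add atoms: sodium hydride, [Na+].[H-] (its sodium sits in 9 only)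
Why: This is the same phenoxide O-sulfonylation with an alkyl chlorosulfate as in step 2; the phenol is far more acidic than the alkyne C–H, so one equivalent of base addresses oxygen only, and placing the diester after step 4 keeps it away from methanolic carbonate.

**Step 6**
Reactants: 6 3,5-dihydroxy-4-iodophenyl neopentyl sulfate; 10 2-(benzyloxy)-5-ethynylphenyl neopentyl sulfate (1.2 equiv); 11 carbon monoxide
Product: 14 4'-O-benzylluteolin 7,3'-bis(neopentyl sulfate), via aryl ynone 12 (not isolated), via diethylamino enone 13 (not isolated)
Conditions: PdCl2(dppf) (5 mol %), Et2NH (5 equiv), DMF, CO (5 bar), 60 °C, no copper; aq. citric acid work-up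
Reagents that add atoms: diethylamine, CCNCC (its atoms sit in 13 only and leave again on ring closure)
Why: Pd(0) inserts into the C–I bond of 6, CO migrates in to give the aroyl–palladium species, the amine-deprotonated alkyne 10 is transferred, and reductive elimination delivers ynone 12, which sets C4a–C4 and C4–C3. Diethylamine then adds to the β-carbon of 12 to give the push–pull enone 13, and one ortho-hydroxyl attacks that same carbon (the future C2) and expels the amine, so ring C closes by a 6-endo-trig addition–elimination that forms O1–C2. The closest known reaction type is the palladium-catalysed carbonylative Sonogashira coupling–cyclisation of 2-iodophenols with terminal arylacetylenes in secondary-amine media, an established flavone synthesis. No stereocentre is created. Three selectivities matter: carbonylative over direct coupling (copper-free conditions, CO pressure and the two ortho substituents favour CO insertion over the direct alkynyl transfer that would end in a benzofuran), flavone over aurone (13 has no triple bond left for 5-exo attack and is electrophilic only at C2), and O1 against O5 (no choice arises, since the mirror plane of 6 through C–I and C–OSO3 makes both hydroxyls identical and the unused one ends as the chelated 5-OH). The neopentyl diesters should pass because their α-carbon is shielded from amine SN2 attack and esters of this type tolerate secondary amines, which is why the temperature is held at 60 °C and the amine at a few equivalents.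

**Step 7**
Reactants: 14 4'-O-benzylluteolin 7,3'-bis(neopentyl sulfate)
Product: 15 disodium 4'-O-benzylluteolin 7,3'-disulfate
Conditions: NaN3 (5 equiv), DMF, 65 °C; C18 desalting
Reagents that add atoms: sodium azide, [Na+].[N-]=[N+]=[N-]
Why: SN2 dealkylation of neopentyl aryl sulfate diesters by the small azide ion in a dipolar aprotic solvent is the established unmasking of this group, with the aryl sulfate monoanion as leaving group, and the benzyl ether still in place keeps O4' from attacking the neighbouring sulfur.

**Step 8**
Reactants: 15 disodium 4'-O-benzylluteolin 7,3'-disulfate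
Product: 16 disodium luteolin 7,3'-disulfate
Conditions: H2 (1 atm), 10 % Pd/C, MeOH–H2O, rt
Reagents that add atoms: none
Why: This is catalytic hydrogenolysis of an aryl benzyl ether, and both aryl sulfate monoester salts and the flavone C2–C3 double bond normally survive Pd/C at one atmosphere in neutral medium.

**Step 9**
Reactants: 16 disodium luteolin 7,3'-disulfate
Product: 17 luteolin 7,3'-disulfate (free acid, target)
Conditions: Dowex 50WX8 (H+ form), H2O, 0–5 °C; immediate freeze-drying
Reagents that add atoms: none
Why: Cation exchange on a sulfonic acid resin swaps Na+ for H+ without touching any covalent bond, and cold handling with prompt lyophilisation limits acid-catalysed hydrolysis of the aryl sulfates.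

**Compound list**
1 | neopentyl alcohol | CC(C)(C)CO | starting material
2 | neopentyl chlorosulfate | CC(C)(C)COS(=O)(=O)Cl | intermediate
3 | phloroglucinol | Oc1cc(O)cc(O)c1 | starting material
4 | sodium 3,5-dihydroxyphenolate | [Na+].[O-]c1cc(O)cc(O)c1 | intermediate
5 | 3,5-dihydroxyphenyl neopentyl sulfate | Oc1cc(O)cc(OS(=O)(=O)OCC(C)(C)C)c1 | intermediate
6 | 3,5-dihydroxy-4-iodophenyl neopentyl sulfate | Oc1cc(OS(=O)(=O)OCC(C)(C)C)cc(O)c1I | intermediate
7 | 4-(benzyloxy)-3-hydroxybenzaldehyde | O=Cc1ccc(OCc2ccccc2)c(O)c1 | starting material
8 | 2-(benzyloxy)-5-ethynylphenol | C#Cc1ccc(OCc2ccccc2)c(O)c1 | intermediate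
9 | sodium 2-(benzyloxy)-5-ethynylphenolate | [Na+].C#Cc1ccc(OCc2ccccc2)c([O-])c1 | intermediate
10 | 2-(benzyloxy)-5-ethynylphenyl neopentyl sulfate | C#Cc1ccc(OCc2ccccc2)c(OS(=O)(=O)OCC(C)(C)C)c1 | intermediate
11 | carbon monoxide | [C-]#[O+] | starting material
12 | 1-(2,6-dihydroxy-4-{[(neopentyloxy)sulfonyl]oxy}phenyl)-3-(4-(benzyloxy)-3-{[(neopentyloxy)sulfonyl]oxy}phenyl)prop-2-yn-1-one | O=C(C#Cc1ccc(OCc2ccccc2)c(OS(=O)(=O)OCC(C)(C)C)c1)c1c(O)cc(OS(=O)(=O)OCC(C)(C)C)cc1O | intermediate
13 | (E)-3-(diethylamino) enone from 12 and diethylamine (drawn E; the push–pull double bond isomerises freely and its geometry has no bearing on closure) | O=C(/C=C(/N(CC)CC)c1ccc(OCc2ccccc2)c(OS(=O)(=O)OCC(C)(C)C)c1)c1c(O)cc(OS(=O)(=O)OCC(C)(C)C)cc1O | intermediate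
14 | 4'-O-benzylluteolin 7,3'-bis(neopentyl sulfate) | O=c1cc(-c2ccc(OCc3ccccc3)c(OS(=O)(=O)OCC(C)(C)C)c2)oc2cc(OS(=O)(=O)OCC(C)(C)C)cc(O)c12 | intermediate
15 | disodium 4'-O-benzylluteolin 7,3'-disulfate | O=c1cc(-c2ccc(OCc3ccccc3)c(OS(=O)(=O)[O-])c2)oc2cc(OS(=O)(=O)[O-])cc(O)c12.[Na+].[Na+] | intermediate
16 | disodium luteolin 7,3'-disulfate | O=c1cc(-c2ccc(O)c(OS(=O)(=O)[O-])c2)oc2cc(OS(=O)(=O)[O-])cc(O)c12.[Na+].[Na+] | intermediate
17 | luteolin 7,3'-disulfate | O=c1cc(-c2ccc(O)c(OS(=O)(=O)O)c2)oc2cc(OS(=O)(=O)O)cc(O)c12 | target

**Step count**
Total steps: 9.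
Longest linear sequence: 7 (steps 1, 2, 3, 6, 7, 8, 9).

**Steps most likely to fail**

**1. Step 6.**
- What may go wrong:
  - The aroyl–palladium species may be captured by diethylamine or by a phenoxide oxygen instead of the acetylide.
  - The electron-rich iodoresorcinolate may suffer hydrodeiodination.
  - Direct alkynylation may be followed by benzofuran closure.
  - Aminolysis at sulfur may strip the O7 diester once the electron-poor chromone exists.
- Fallback, setting out from 6 and returning at 14:
  - Both phenols of 6 are capped with Ac2O/pyridine to give 2-iodo-5-{[(neopentyloxy)sulfonyl]oxy}-1,3-phenylene diacetate F1. This is a neutral, less electron-rich iodide with no free oxygen nucleophile.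
  - F1, 10 and 11 are joined in a plain carbonylative Sonogashira coupling that uses only a tertiary amine (PdCl2(PPh3)2, Et3N, THF, CO, rt to 40 °C), and the diacetoxy ynone F2 is isolated.
  - In a separate, metal-free operation, Et2NH in DMF cleaves both acetates, adds to the triple bond and lets a phenol close. This runs through 12 and 13 to 14, so bond formation and ring closure can be optimised apart from each other.

**2. Step 2.**
- What may go wrong: the statistical reaction may run on to bis- and tris-esters, the chlorosulfate may attack the very electron-rich ring at carbon, and material may be lost in separating the mixture.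
- Fallback, setting out from 2 and returning at 5:
  - Commercial 3,5-bis(benzyloxy)phenol F3 has one free hydroxyl only. NaH converts it into sodium 3,5-bis(benzyloxy)phenolate F4, which is sulfated with 2 to 3,5-bis(benzyloxy)phenyl neopentyl sulfate F5.
  - Hydrogenolysis (H2, Pd/C, EtOAc–EtOH, rt) then frees both phenols and gives 5, the neopentyl diester being inert to hydrogenation.

**3. Step 7.**
- What may go wrong: azide may attack sulfur rather than the hindered methylene carbon, with loss of sulfate from O7, whose aryloxide is a good leaving group. The reaction may also stall after only one of the two cleavages.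
- Fallback, setting out from 3, 8 and 11 and returning at 15:
  - The diester masks are given up and the sulfates are introduced after ring C exists.
  - Iodination of 3 (I2, NaHCO3, THF–H2O, 0 °C) gives 2-iodophloroglucinol F6, which is used fresh. Under the conditions of step 6 it combines with 8 and 11 through the trihydroxyphenyl ynone F7 and the diethylamino enone F8 to 4'-O-benzylluteolin F9.
  - In F9 only O7–H and O3'–H are free to react, because O4' is benzylated and O5–H is locked in the hydrogen bond to the C4 carbonyl. Me3N·SO3 with Na2CO3 in aqueous dioxane, the usual sulfation of flavonoid phenols, should therefore give 15 directly as the disodium salt.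

**Further compounds**
F1 | step 6 | 2-iodo-5-{[(neopentyloxy)sulfonyl]oxy}-1,3-phenylene diacetate | CC(=O)Oc1cc(OS(=O)(=O)OCC(C)(C)C)cc(OC(C)=O)c1I
F2 | step 6 | 1-(2,6-diacetoxy-4-{[(neopentyloxy)sulfonyl]oxy}phenyl)-3-(4-(benzyloxy)-3-{[(neopentyloxy)sulfonyl]oxy}phenyl)prop-2-yn-1-one | CC(=O)Oc1cc(OS(=O)(=O)OCC(C)(C)C)cc(OC(C)=O)c1C(=O)C#Cc1ccc(OCc2ccccc2)c(OS(=O)(=O)OCC(C)(C)C)c1
F3 | step 2 | 3,5-bis(benzyloxy)phenol (bought) | Oc1cc(OCc2ccccc2)cc(OCc2ccccc2)c1
F4 | step 2 | sodium 3,5-bis(benzyloxy)phenolate | [Na+].[O-]c1cc(OCc2ccccc2)cc(OCc2ccccc2)c1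
F5 | step 2 | 3,5-bis(benzyloxy)phenyl neopentyl sulfate | CC(C)(C)COS(=O)(=O)Oc1cc(OCc2ccccc2)cc(OCc2ccccc2)c1
F6 | step 7 | 2-iodophloroglucinol | Oc1cc(O)c(I)c(O)c1
F7 | step 7 | 3-[4-(benzyloxy)-3-hydroxyphenyl]-1-(2,4,6-trihydroxyphenyl)prop-2-yn-1-one | O=C(C#Cc1ccc(OCc2ccccc2)c(O)c1)c1c(O)cc(O)cc1O
F8 | step 7 | (E)-3-[4-(benzyloxy)-3-hydroxyphenyl]-3-(diethylamino)-1-(2,4,6-trihydroxyphenyl)prop-2-en-1-one | O=C(/C=C(/N(CC)CC)c1ccc(OCc2ccccc2)c(O)c1)c1c(O)cc(O)cc1O
F9 | step 7 | 4'-O-benzylluteolin | O=c1cc(-c2ccc(OCc3ccccc3)c(O)c2)oc2cc(O)cc(O)c12
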